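**Plan**

- **Numbering:** the diketone chain is C1–C4, with C1 and C4 the carbonyls. C5 (on C2) and C6 (on C3) are the benzylic carbons. Ring A is each 2,4-dihydroxyphenyl on C1/C4, and ring B is each 4-hydroxyphenyl on C5/C6.
- **Retrosynthesis:** six phenol protecting groups come off first. The C1–ring A and C4–ring A bonds are then cut, giving a bis-Weinreb amide and an aryllithium. The C5–ring B and C6–ring B bonds are cut last, giving two methyl C–H bonds and an aryl iodide.
- **Enabling feature:** the remaining C1–C6 unit is meso-2,3-dimethylsuccinic acid. C5 and C6 are methyl groups β to the C1 and C4 amide carbonyls, so each amide can steer palladium onto its own methyl group.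
- **Forward direction:** no ring is formed. The six-carbon core grows outward at both ends at once through diamide formation, twofold C–H arylation (rings B), twofold acylation of an aryllithium (rings A) and global hydrogenolysis.
- **Stereochemistry:** the C2/C3 relationship is bought with the diacid, and no later step breaks a bond at C2 or C3.

Key step: step 2

Remark: with identical substituents and opposite descriptors (2S,3R) the target is the achiral meso isomer; the desymmetrised intermediates 2 and 5 therefore arise as racemates and are drawn as one enantiomer of the correct relative configuration.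

**Step 1**
Reactants: 1 meso-2,3-dimethylsuccinic acid
Product: 3 meso-N1,N4-dimethoxy-N1,N4,2,3-tetramethylsuccinamide, via monoamide acid 2 (not isolated)
Conditions: MeNH(OMe)·HCl (2.6 equiv), EDC·HCl (2.6 equiv), HOBt (2.6 equiv), N-methylmorpholine (3.0 equiv), CH2Cl2, 0 °C → rt
Reagents that add atoms: N,O-dimethylhydroxylamine hydrochloride, CNOC.Cl
Why: Carbodiimide/HOBt amide coupling (Weinreb amide formation) at both carboxyl groups should work because a secondary amine cannot close an imide, and the weak base and low temperature leave the C2–H and C3–H bonds intact, so the meso configuration is carried over.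

**Step 2**
Reactants: 3 meso-N1,N4-dimethoxy-N1,N4,2,3-tetramethylsuccinamide; 4 1-(benzyloxy)-4-iodobenzene
Product: 6 meso-2,3-bis[4-(benzyloxy)benzyl]-N1,N4-dimethoxy-N1,N4-dimethylsuccinamide, via monoarylated diamide 5 (not isolated)
Conditions: 4 (3.0 equiv), Pd(OAc)2 (20 mol %), pyridine-3-sulfonic acid (40 mol %), AgOAc (4.0 equiv), (CF3)2CHOH, 90 °C, sealed tube
Reagents that add atoms: none
Why: Divalent palladium, kept cationic and electrophilic by the zwitterionic pyridine-3-sulfonate ligand, binds the carbonyl oxygen of one Weinreb amide of 3 and cleaves a C–H bond of the methyl group on the adjacent carbon by concerted metalation–deprotonation to a five-membered palladacycle; oxidative addition of 4 (to tetravalent palladium) and C–C reductive elimination make the C5–ring B bond, AgOAc removes iodide as AgI, and the same cycle on 5 makes the C6–ring B bond. The closest known reaction is the pyridinesulfonic-acid-enabled, Pd(OAc)2-catalysed β-C(sp3)–H arylation of aliphatic Weinreb amides with aryl iodides, a weakly coordinating relative of the 8-aminoquinoline-amide arylation, run here at both ends of one molecule. No ring is closed and no stereocentre is created: C2 and C3 keep the purchased meso relationship because their C–H bonds are not broken, acetate in (CF3)2CHOH is far too weak a base to enolise an amide, and β-hydride elimination towards C2–H or C3–H is held back by the rigid chelate. The step needs primary over tertiary and secondary C–H selectivity: the methine β to each carbonyl (C3 for the C1 amide, C2 for the C4 amide) is tertiary and too crowded for concerted metalation, the α-methine would require a four-membered palladacycle, and the benzylic CH2 formed in the first cycle is an acyclic secondary position that a neutral monodentate amide does not activate, so each methyl should take up only one aryl group even with a modest excess of 4. Regiochemistry is degenerate, since each methyl is β to one amide and γ to the other and either mode of direction arylates the same carbon. The directing groups are not removed but become the acyl donors of step 4.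

**Step 3**
Reactants: 7 4-bromoresorcinol (4-bromobenzene-1,3-diol)
Product: 8 2,4-bis(benzyloxy)-1-bromobenzene
Conditions: BnBr (2.3 equiv), K2CO3 (3.0 equiv), DMF, 60 °C
Reagents that add atoms: benzyl bromide, BrCc1ccccc1
Why: In this Williamson ether synthesis both phenoxides of 7 displace bromide from benzyl bromide by SN2, while the aryl C–Br bond is inert under these conditions.

**Step 4**
Reactants: 6 meso-2,3-bis[4-(benzyloxy)benzyl]-N1,N4-dimethoxy-N1,N4-dimethylsuccinamide; 8 2,4-bis(benzyloxy)-1-bromobenzene
Product: 11 meso-1,4-bis[2,4-bis(benzyloxy)phenyl]-2,3-bis[4-(benzyloxy)benzyl]butane-1,4-dione, via aryllithium 9 (not isolated), via dilithium bis-adduct 10 (not isolated)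
Conditions: 8 (3.0 equiv), n-BuLi (2.9 equiv), THF, −78 °C, 30 min; then 6 in THF, −78 → −30 °C; AcOH/THF quench at −78 °C, then pH 7 buffer
Reagents that add atoms: none
Why: This is a Weinreb ketone synthesis at both termini, a mode of 1,4-diketone formation established for succinic bis-Weinreb amides, in which 9 from Br/Li exchange adds to each amide to give the N-methoxy-chelated tetrahedral adduct 10, which neither collapses (no over-addition) nor carries an enolisable carbonyl, so C2 and C3 stay untouched until the cold acidic quench releases the diketone.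

**Step 5**
Reactants: 11 meso-1,4-bis[2,4-bis(benzyloxy)phenyl]-2,3-bis[4-(benzyloxy)benzyl]butane-1,4-dione
Product: 12 meso-(2R,3S)-1,4-bis(2,4-dihydroxyphenyl)-2,3-bis(4-hydroxybenzyl)butane-1,4-dione (target)
Conditions: H2 (1 atm), Pd/C (10 wt % Pd), THF/MeOH 1:1, rt, stopped when hydrogen uptake ends
Reagents that add atoms: none
Why: Catalytic hydrogenolysis of the six aryl benzyl ethers runs under neutral conditions, the electron-rich and (once the ortho benzyl is lost) hydrogen-bonded 2,4-dioxygenated aryl ketones resist reduction at 1 atm, and the absence of acid or base leaves C2 and C3 unchanged.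

**Compound list**

1 | meso-2,3-dimethylsuccinic acid | OC(=O)[C@@H](C)[C@@H](C)C(=O)O | starting material
2 | rac-(2R,3S)-4-[methoxy(methyl)amino]-2,3-dimethyl-4-oxobutanoic acid (monoamide acid, not isolated) | CON(C)C(=O)[C@@H](C)[C@@H](C)C(=O)O | intermediate
3 | meso-N1,N4-dimethoxy-N1,N4,2,3-tetramethylsuccinamide | CON(C)C(=O)[C@@H](C)[C@@H](C)C(=O)N(C)OC | intermediate
4 | 1-(benzyloxy)-4-iodobenzene | Ic1ccc(OCc2ccccc2)cc1 | starting material
5 | rac-(2S,3R)-2-[4-(benzyloxy)benzyl]-N1,N4-dimethoxy-N1,N4,3-trimethylsuccinamide (monoarylated diamide, not isolated) | CON(C)C(=O)[C@@H](Cc1ccc(OCc2ccccc2)cc1)[C@@H](C)C(=O)N(C)OC | intermediate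
6 | meso-2,3-bis[4-(benzyloxy)benzyl]-N1,N4-dimethoxy-N1,N4-dimethylsuccinamide | CON(C)C(=O)[C@@H](Cc1ccc(OCc2ccccc2)cc1)[C@@H](Cc1ccc(OCc2ccccc2)cc1)C(=O)N(C)OC | intermediate
7 | 4-bromoresorcinol | Oc1ccc(Br)c(O)c1 | starting material
8 | 2,4-bis(benzyloxy)-1-bromobenzene | Brc1ccc(OCc2ccccc2)cc1OCc1ccccc1 | intermediate
9 | [2,4-bis(benzyloxy)phenyl]lithium (not isolated) | [Li]c1ccc(OCc2ccccc2)cc1OCc1ccccc1 | intermediate
10 | dilithium 1,4-bis[2,4-bis(benzyloxy)phenyl]-2,3-bis[4-(benzyloxy)benzyl]-1,4-bis[methoxy(methyl)amino]butane-1,4-diolate, meso at C2/C3, C1 and C4 undefined (not isolated) | CON(C)C([O-])(c1ccc(OCc2ccccc2)cc1OCc1ccccc1)[C@@H](Cc1ccc(OCc2ccccc2)cc1)[C@@H](Cc1ccc(OCc2ccccc2)cc1)C([O-])(N(C)OC)c1ccc(OCc2ccccc2)cc1OCc1ccccc1.[Li+].[Li+] | intermediate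
11 | meso-1,4-bis[2,4-bis(benzyloxy)phenyl]-2,3-bis[4-(benzyloxy)benzyl]butane-1,4-dione | O=C(c1ccc(OCc2ccccc2)cc1OCc1ccccc1)[C@@H](Cc1ccc(OCc2ccccc2)cc1)[C@@H](Cc1ccc(OCc2ccccc2)cc1)C(=O)c1ccc(OCc2ccccc2)cc1OCc1ccccc1 | intermediate
12 | meso-(2R,3S)-1,4-bis(2,4-dihydroxyphenyl)-2,3-bis(4-hydroxybenzyl)butane-1,4-dione | O=C(c1ccc(O)cc1O)[C@@H](Cc1ccc(O)cc1)[C@@H](Cc1ccc(O)cc1)C(=O)c1ccc(O)cc1O | target

Total step count: 5
Longest linear sequence: 4 (steps 1, 2, 4, 5)

**Steps most likely to fail**

**Step 2 (twofold C–H arylation).**
- The catalyst may be sequestered by chelation between the two neighbouring amide oxygens or by the N-methoxy oxygen.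
- The reaction may stall after the first arylation as the substrate becomes more crowded.
- The benzyl ethers may slowly solvolyse in the hot acidic fluoroalcohol.
- C2/C3 may scramble through β-hydride elimination and re-insertion.

The fallback gives up the C5/C6–ring B disconnection and builds the C2–C3 bond instead. It sets out from 8 and comes back at 11. Purchased 3-[4-(benzyloxy)phenyl]propanoic acid is converted under the conditions of step 1 into 3-[4-(benzyloxy)phenyl]-N-methoxy-N-methylpropanamide F1. Aryllithium 9, made from 8 as in step 4, adds to it to give 1-[2,4-bis(benzyloxy)phenyl]-3-[4-(benzyloxy)phenyl]propan-1-one F2. The lithium enolate of F2 (LiN(i-Pr)2, THF, −78 °C) is then dimerised oxidatively with CuCl2 in THF/DMF, a known way from aryl alkyl ketones to 2,3-disubstituted 1,4-diketones. This coupling has no built-in preference for the meso isomer. Compound 11 would therefore have to be separated by crystallisation or chromatography from rac-(2S,3S)-1,4-bis[2,4-bis(benzyloxy)phenyl]-2,3-bis[4-(benzyloxy)benzyl]butane-1,4-dione F3. F3 can be returned to the mixture by base-mediated equilibration at C2/C3.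

**Step 4 (twofold aryllithium addition).**
- The basic aryllithium may abstract a proton at C2/C3 or at the N-methoxy group instead of adding.
- The second addition at the crowded α-branched amide may be sluggish.
- Epimerisation may set in once the ketone is released.

The fallback changes the oxidation level of the acceptor. It sets out from 6 and comes back at 11. Reduction of both Weinreb amides with i-Bu2AlH (THF, −78 °C, tartrate work-up) should give meso-2,3-bis[4-(benzyloxy)benzyl]butanedial F4, which is used crude. Addition of 9 at −78 °C to these far more electrophilic carbonyls, where addition should outrun proton transfer, gives 1,4-bis[2,4-bis(benzyloxy)phenyl]-2,3-bis[4-(benzyloxy)benzyl]butane-1,4-diol F5 as a mixture of carbinol epimers, which does not matter. Buffered oxidation with Dess–Martin periodinane (NaHCO3, CH2Cl2) then generates the diketone 11 under essentially neutral conditions.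

**Step 1 (bis-Weinreb amide formation).**
- Partial epimerisation may occur while the carboxyl groups are activated, by enolisation of an activated succinyl species or through cyclisation to an anhydride.
- O→N acyl migration on the carbodiimide adduct may compete.
- The second coupling next to the first bulky amide may be slow.

The fallback avoids carboxyl activation altogether. It sets out from 1 and comes back at 3. Fischer esterification (MeOH, cat. H2SO4, reflux) gives dimethyl meso-2,3-dimethylsuccinate F6. Both ester groups are then aminolysed with the aluminium amide Me(Cl)AlN(OMe)Me, made from AlMe3 and MeNH(OMe)·HCl in CH2Cl2 (0 °C → rt). This is a non-basic, Lewis-acid-mediated ester-to-Weinreb-amide exchange.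

**Further compounds**

F1 | step 2 | 3-[4-(benzyloxy)phenyl]-N-methoxy-N-methylpropanamide | CON(C)C(=O)CCc1ccc(OCc2ccccc2)cc1
F2 | step 2 | 1-[2,4-bis(benzyloxy)phenyl]-3-[4-(benzyloxy)phenyl]propan-1-one | O=C(CCc1ccc(OCc2ccccc2)cc1)c1ccc(OCc2ccccc2)cc1OCc1ccccc1
F3 | step 2 | rac-(2S,3S)-1,4-bis[2,4-bis(benzyloxy)phenyl]-2,3-bis[4-(benzyloxy)benzyl]butane-1,4-dione | O=C(c1ccc(OCc2ccccc2)cc1OCc1ccccc1)[C@@H](Cc1ccc(OCc2ccccc2)cc1)[C@H](Cc1ccc(OCc2ccccc2)cc1)C(=O)c1ccc(OCc2ccccc2)cc1OCc1ccccc1
F4 | step 4 | meso-2,3-bis[4-(benzyloxy)benzyl]butanedial | O=C[C@@H](Cc1ccc(OCc2ccccc2)cc1)[C@@H](Cc1ccc(OCc2ccccc2)cc1)C=O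
F5 | step 4 | 1,4-bis[2,4-bis(benzyloxy)phenyl]-2,3-bis[4-(benzyloxy)benzyl]butane-1,4-diol (meso at C2/C3, carbinol centres undefined) | OC(c1ccc(OCc2ccccc2)cc1OCc1ccccc1)[C@@H](Cc1ccc(OCc2ccccc2)cc1)[C@@H](Cc1ccc(OCc2ccccc2)cc1)C(O)c1ccc(OCc2ccccc2)cc1OCc1ccccc1
F6 | step 1 | dimethyl meso-2,3-dimethylsuccinate | COC(=O)[C@@H](C)[C@@H](C)C(=O)OC
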